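**Strategy.** The O–C2–C1–C15(=C17H2) array of the cis-fused α-methylene-γ-butyrolactone is read as a [2,3]-Wittig retron. The 14-membered carbocycle is therefore never closed by a C–C macrocyclisation: a 17-membered propargylic allylic ether (C2H2–O–C17H2–C15(C16H2OTBS)=C1H–C14, alkyne at C3≡C4, made by ring-closing alkyne metathesis) is contracted by an enantioselective [2,3]-Wittig rearrangement. This single operation forms the ring bond C1–C2, sets both stereocentres (cis), places the oxygen on C2 and unveils the exocyclic C15=C17 methylene, while the temporary O–C17 bond is cleaved. The alkyne that directs deprotonation later becomes the (E)-C3=C4 methyl alkene, and C16 is oxidised to the lactone carbonyl.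

Key step: step 15

Numbering (cembrane): C1 and C2 are the ring-fusion carbons (C2 bears O); C3=C4(Me), C7=C8(C19H2OAc) and C11=C12(Me) are the ring alkenes; C15 is the lactone α-carbon, C16 the carbonyl, C17 the exocyclic CH2. The target is (1S,2S), cis-fused, with ring carbons trans across all three ring alkenes. TBDPS = tert-butyldiphenylsilyl, TBS = tert-butyldimethylsilyl.

The enantiomer of lithium bis(1-phenylethyl)amide that removes the C2 proton leading to 25 is fixed in a first screen, and the route is written for it.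

**Step 1**
Reactants: 1 hex-4-yn-1-ol
Product: 2 hex-4-ynal
Conditions: TEMPO (10 mol %), PhI(OAc)2 (1.1 equiv), CH2Cl2, rt
Reagents that add atoms: none
Why: Oxoammonium (TEMPO) oxidation of a primary alcohol stops at the aldehyde under anhydrous conditions and leaves the internal alkyne untouched.

**Step 2**
Reactants: 3 2-bromoprop-2-en-1-ol
Product: 4 [(2-bromoprop-2-en-1-yl)oxy](tert-butyl)diphenylsilane
Conditions: TBDPSCl, imidazole, CH2Cl2, 0 °C → rt
Reagents that add atoms: tert-butyl(chloro)diphenylsilane, CC(C)(C)[Si](Cl)(c1ccccc1)c1ccccc1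
Why: Standard silylation of a primary alcohol installs the robust C19–O protecting group that is carried to step 20.

**Step 3**
Reactants: 4 [(2-bromoprop-2-en-1-yl)oxy](tert-butyl)diphenylsilane; 2 hex-4-ynal
Product: 6 rac-2-(TBDPSO-methyl)oct-1-en-6-yn-3-ol, via vinyllithium 5 (not isolated)
Conditions: t-BuLi (2.0 equiv), Et2O, −78 °C; then 2, −78 °C; aq NH4Cl
Reagents that add atoms: none
Why: Bromine–lithium exchange followed by 1,2-addition of the vinyllithium to the aldehyde should give the 2-substituted allylic alcohol, kept at −78 °C to suppress β-elimination; the carbinol centre is racemic and is destroyed in step 4.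

**Step 4**
Reactants: 6 rac-2-(TBDPSO-methyl)oct-1-en-6-yn-3-ol; 7 triethyl orthoacetate
Product: 9 ethyl (4Z)-4-(TBDPSO-methyl)dec-4-en-8-ynoate, via ketene acetal 8 (not isolated)
Conditions: EtCO2H (cat.), neat 7 (6 equiv), 140 °C, EtOH distilled off
Reagents that add atoms: none
Why: Johnson–Claisen rearrangement through a chair transition state with the C6 chain equatorial should place that chain trans to the new C9–C10 arm and cis to CH2OTBDPS, which is the C7=C8 geometry of the target.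

**Step 5**
Reactants: 9 ethyl (4Z)-4-(TBDPSO-methyl)dec-4-en-8-ynoate
Product: 10 (4Z)-4-(TBDPSO-methyl)dec-4-en-8-ynal
Conditions: DIBAL-H (1.1 equiv), CH2Cl2, −78 °C; MeOH, then aq Rochelle salt
Reagents that add atoms: none
Why: Partial reduction of the ester with DIBAL-H at −78 °C should stop at the aldehyde through the stable tetrahedral aluminate; alkene, alkyne and silyl ether are inert.

**Step 6**
Reactants: 10 (4Z)-4-(TBDPSO-methyl)dec-4-en-8-ynal; 11 isopropenylmagnesium bromide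
Product: 12 rac-(6Z)-2-methyl-6-(TBDPSO-methyl)dodeca-1,6-dien-10-yn-3-ol
Conditions: THF, −78 → 0 °C; aq NH4Cl
Reagents that add atoms: none
Why: Grignard 1,2-addition gives the 2-methylallylic alcohol; the carbinol centre is racemic and is consumed in step 7.

**Step 7**
Reactants: 12 rac-(6Z)-2-methyl-6-(TBDPSO-methyl)dodeca-1,6-dien-10-yn-3-ol; 7 triethyl orthoacetate
Product: 14 ethyl (4E,8Z)-4-methyl-8-(TBDPSO-methyl)tetradeca-4,8-dien-12-ynoate, via ketene acetal 13 (not isolated)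
Conditions: EtCO2H (cat.), neat 7 (6 equiv), 140 °C, EtOH distilled off
Reagents that add atoms: none
Why: A second Johnson–Claisen rearrangement (chair, C10 chain equatorial) should give the (E)-trisubstituted C11=C12 methyl alkene and deliver C1 as the ester carbon.

**Step 8**
Reactants: 14 ethyl (4E,8Z)-4-methyl-8-(TBDPSO-methyl)tetradeca-4,8-dien-12-ynoate
Product: 15 (4E,8Z)-4-methyl-8-(TBDPSO-methyl)tetradeca-4,8-dien-12-ynal
Conditions: DIBAL-H (1.1 equiv), CH2Cl2, −78 °C; MeOH, then aq Rochelle salt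
Reagents that add atoms: none
Why: Partial DIBAL-H reduction of the ester to the aldehyde, as in step 5.

**Step 9**
Reactants: 15 (4E,8Z)-4-methyl-8-(TBDPSO-methyl)tetradeca-4,8-dien-12-ynal; 16 methyl acrylate
Product: 17 methyl rac-(6E,10Z)-3-hydroxy-6-methyl-2-methylidene-10-(TBDPSO-methyl)hexadeca-6,10-dien-14-ynoate
Conditions: DABCO (1.0 equiv), 16 (5 equiv), MeOH (2 equiv), rt, 3–7 d
Reagents that add atoms: none
Why: Morita–Baylis–Hillman reaction attaches C15 with C16 (ester) and C17 (CH2=) in one atom-economic step; the carbinol centre is racemic and becomes sp2 in step 10.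

**Step 10**
Reactants: 17 methyl rac-(6E,10Z)-3-hydroxy-6-methyl-2-methylidene-10-(TBDPSO-methyl)hexadeca-6,10-dien-14-ynoate
Product: 18 methyl (2Z,6E,10Z)-2-(bromomethyl)-6-methyl-10-(TBDPSO-methyl)hexadeca-2,6,10-trien-14-ynoate
Conditions: NBS, Me2S, CH2Cl2, 0 °C → rt
Reagents that add atoms: N-bromosuccinimide, O=C1CCC(=O)N1Br
Why: Corey–Kim-type activation of the Baylis–Hillman alcohol and SN2′ attack of bromide should give the transposed allylic bromide as the favoured (Z)-isomer (chain trans to the ester), which fixes C14 cis to C17 as the key step requires.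

**Step 11**
Reactants: 18 methyl (2Z,6E,10Z)-2-(bromomethyl)-6-methyl-10-(TBDPSO-methyl)hexadeca-2,6,10-trien-14-ynoate
Product: 19 (2Z,6E,10Z)-2-(bromomethyl)-6-methyl-10-(TBDPSO-methyl)hexadeca-2,6,10-trien-14-yn-1-ol
Conditions: DIBAL-H (2.2 equiv), CH2Cl2, −78 °C; aq Rochelle salt
Reagents that add atoms: none
Why: DIBAL-H 1,2-reduction of the conjugated ester to the allylic alcohol (C16) at −78 °C should leave the primary allylic bromide intact.

**Step 12**
Reactants: 19 (2Z,6E,10Z)-2-(bromomethyl)-6-methyl-10-(TBDPSO-methyl)hexadeca-2,6,10-trien-14-yn-1-ol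
Product: 20 (2Z,6E,10Z)-2-(bromomethyl)-1-(TBSO)-6-methyl-10-(TBDPSO-methyl)hexadeca-2,6,10-trien-14-yne
Conditions: TBSOTf, 2,6-lutidine, CH2Cl2, −78 °C
Reagents that add atoms: tert-butyldimethylsilyl trifluoromethanesulfonate, CC(C)(C)[Si](C)(C)OS(=O)(=O)C(F)(F)F
Why: Silylation with a triflate and a non-nucleophilic base protects C16–OH without N-alkylation by the allylic bromide, and the TBS group stays distinguishable from TBDPS.

**Step 13**
Reactants: 20 (2Z,6E,10Z)-2-(bromomethyl)-1-(TBSO)-6-methyl-10-(TBDPSO-methyl)hexadeca-2,6,10-trien-14-yne; 21 but-2-yn-1-ol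
Product: 22 (2E,6E,10Z)-2-[(but-2-yn-1-yloxy)methyl]-1-(TBSO)-6-methyl-10-(TBDPSO-methyl)hexadeca-2,6,10-trien-14-yne
Conditions: NaH, THF, 0 °C; then 20, n-Bu4NI (cat.), 0 °C → rt
Reagents that add atoms: none
Why: Williamson etherification by SN2 at the primary allylic bromide installs the O–C2 unit with retention of the C1=C15 geometry (the descriptor changes only through CIP priorities).

**Step 14**
Reactants: 22 (2E,6E,10Z)-2-[(but-2-yn-1-yloxy)methyl]-1-(TBSO)-6-methyl-10-(TBDPSO-methyl)hexadeca-2,6,10-trien-14-yne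
Product: 23 (7Z,11E,15E)-12-methyl-8-(TBDPSO-methyl)-16-(TBSO-methyl)-1-oxacycloheptadeca-7,11,15-trien-3-yne
Conditions: [Mo(≡CC6H4-4-OMe)(OSiPh3)3] (5 mol %), 5 Å MS, toluene (2 mM), rt → 50 °C
Reagents that add atoms: none
Why: Ring-closing alkyne metathesis of the two methyl-capped alkynes, driven by trapping of but-2-yne on molecular sieves, should close the strain-free 17-membered cycloalkyne without touching the three alkenes or the silyl ethers.

**Step 15**
Reactants: 23 (7Z,11E,15E)-12-methyl-8-(TBDPSO-methyl)-16-(TBSO-methyl)-1-oxacycloheptadeca-7,11,15-trien-3-yne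
Product: 25 (1R,6Z,10E,14S)-11-methyl-7-(TBDPSO-methyl)-14-[3-(TBSO)prop-1-en-2-yl]cyclotetradeca-6,10-dien-2-yn-1-ol, via propargyllithium 24 (not isolated)
Conditions: C2-symmetric bis(1-phenylethyl)amine (3 equiv; in the antipode that leads to 25), n-BuLi (2.8 equiv), THF, −40 → −15 °C; aq NH4Cl
Reagents that add atoms: none
Why: The C2-symmetric lithium amide removes one enantiotopic proton at C2, the only C–H that is both propargylic and α to oxygen, and the α-alkoxy propargyllithium 24 undergoes a concerted suprafacial [2,3]-sigmatropic shift through a five-membered envelope transition state in which C2–C1 forms as O–C17 breaks and the double bond moves to C15=C17. The closest known reaction type is the [2,3]-Wittig ring contraction of macrocyclic propargylic allylic ethers, including its enantioselective variant with chiral lithium amide bases. The 14-membered carbocycle is closed by transannular attack of C2 on C1 across the ether bridge, exo to the C1=C15 double bond (formally 14-exo-trig within a five-centre array), so the 17-membered ring contracts by three atoms and no high-dilution C–C macrocyclisation is needed. C2 is set by the chiral base (reagent control), and C1 is set relative to C2 by the transition state: with the alkynyl group exo on the envelope (reinforced by the CH2OTBS group on C15) and C14 cis to C17 across C1=C15, the syn (1,2-cis) isomer required for the cis-lactone should result. The step needs regioselective deprotonation (secured by the alkyne), [2,3] over [1,2] shift (low temperature, lithium counter-ion), syn selectivity (olefin geometry fixed in step 10) and enantioselectivity (chiral amide).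

**Step 16**
Reactants: 25 (1R,6Z,10E,14S)-11-methyl-7-(TBDPSO-methyl)-14-[3-(TBSO)prop-1-en-2-yl]cyclotetradeca-6,10-dien-2-yn-1-ol
Product: 27 (1R,2Z,6Z,10E,14S)-3-iodo-11-methyl-7-(TBDPSO-methyl)-14-[3-(TBSO)prop-1-en-2-yl]cyclotetradeca-2,6,10-trien-1-ol, via alkenylaluminate 26 (not isolated)
Conditions: Red-Al (1.6 equiv), THF, 0 °C → rt; EtOAc (quench of excess hydride); I2, THF, −78 → 0 °C
Reagents that add atoms: iodine, II
Why: Hydroxyl-directed trans-hydroalumination of the propargylic alcohol delivers hydride to C3 and aluminium to C4 in a five-membered alkoxyaluminate, and iodinolysis with retention should give the vinyl iodide with iodine cis to C2; no stereocentre is touched.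

**Step 17**
Reactants: 27 (1R,2Z,6Z,10E,14S)-3-iodo-11-methyl-7-(TBDPSO-methyl)-14-[3-(TBSO)prop-1-en-2-yl]cyclotetradeca-2,6,10-trien-1-ol
Product: 28 (1S,2E,6Z,10E,14S)-3,11-dimethyl-7-(TBDPSO-methyl)-14-[3-(TBSO)prop-1-en-2-yl]cyclotetradeca-2,6,10-trien-1-ol
Conditions: Me2CuLi (5 equiv, from MeLi and CuI), Et2O, 0 °C; aq NH4Cl/NH3
Reagents that add atoms: lithium dimethylcuprate, [Li+].C[Cu-]C
Why: Corey–Posner coupling of the vinyl iodide with the cuprate proceeds with retention and should give the (E)-C3=C4 methyl alkene with ring carbons trans (the C1 descriptor changes only through CIP priorities).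

**Step 18**
Reactants: 28 (1S,2E,6Z,10E,14S)-3,11-dimethyl-7-(TBDPSO-methyl)-14-[3-(TBSO)prop-1-en-2-yl]cyclotetradeca-2,6,10-trien-1-ol
Product: 29 (1S,2E,6Z,10E,14S)-14-(3-hydroxyprop-1-en-2-yl)-3,11-dimethyl-7-(TBDPSO-methyl)cyclotetradeca-2,6,10-trien-1-ol
Conditions: PPTS (0.2 equiv), MeOH, rt
Reagents that add atoms: none
Why: Mild acid-catalysed methanolysis cleaves a primary TBS ether much faster than a primary TBDPS ether, which frees C16–OH only.

**Step 19**
Reactants: 29 (1S,2E,6Z,10E,14S)-14-(3-hydroxyprop-1-en-2-yl)-3,11-dimethyl-7-(TBDPSO-methyl)cyclotetradeca-2,6,10-trien-1-ol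
Product: 31 (3aS,6E,10Z,14E,15aS)-6,14-dimethyl-3-methylidene-10-(TBDPSO-methyl)-3a,4,5,8,9,12,13,15a-octahydrocyclotetradeca[b]furan-2(3H)-one, via lactol 30 (not isolated)
Conditions: TEMPO (0.2 equiv), PhI(OAc)2 (2.5 equiv), CH2Cl2, rt
Reagents that add atoms: none
Why: Oxoammonium oxidation is selective for the primary allylic alcohol; the resulting enal is trapped by the C2 hydroxyl as lactol 30 and oxidised on (oxidative lactonisation of a 1,4-diol), so the cis fusion set in step 15 is carried into the α-methylene-γ-butyrolactone.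

**Step 20**
Reactants: 31 (3aS,6E,10Z,14E,15aS)-6,14-dimethyl-3-methylidene-10-(TBDPSO-methyl)-3a,4,5,8,9,12,13,15a-octahydrocyclotetradeca[b]furan-2(3H)-one
Product: 32 (3aS,6E,10Z,14E,15aS)-10-(hydroxymethyl)-6,14-dimethyl-3-methylidene-3a,4,5,8,9,12,13,15a-octahydrocyclotetradeca[b]furan-2(3H)-one
Conditions: HF·pyridine, pyridine, THF, 0 °C → rt
Reagents that add atoms: none
Why: Buffered fluoride desilylation removes the TBDPS group under non-basic conditions that spare the Michael-acceptor lactone and the allylic C2–O bond.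

**Step 21**
Reactants: 32 (3aS,6E,10Z,14E,15aS)-10-(hydroxymethyl)-6,14-dimethyl-3-methylidene-3a,4,5,8,9,12,13,15a-octahydrocyclotetradeca[b]furan-2(3H)-one
Product: 33 [(3aS,6E,10Z,14E,15aS)-6,14-dimethyl-3-methylidene-2-oxo-2,3,3a,4,5,8,9,12,13,15a-decahydrocyclotetradeca[b]furan-10-yl]methyl acetate (CNP0158848.2)
Conditions: Ac2O, pyridine, DMAP (cat.), CH2Cl2, 0 °C
Reagents that add atoms: acetic anhydride, CC(=O)OC(C)=O
Why: DMAP-catalysed acetylation of the primary allylic alcohol completes the target without affecting either stereocentre.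

**Compound list**

1 | hex-4-yn-1-ol | CC#CCCCO | starting material
2 | hex-4-ynal | CC#CCCC=O | intermediate
3 | 2-bromoprop-2-en-1-ol | C=C(Br)CO | starting material
4 | [(2-bromoprop-2-en-1-yl)oxy](tert-butyl)diphenylsilane | C=C(Br)CO[Si](c1ccccc1)(c1ccccc1)C(C)(C)C | intermediate
5 | [3-(TBDPSO)prop-1-en-2-yl]lithium | [Li]C(=C)CO[Si](c1ccccc1)(c1ccccc1)C(C)(C)C | intermediate
6 | rac-2-(TBDPSO-methyl)oct-1-en-6-yn-3-ol | CC#CCCC(O)C(=C)CO[Si](c1ccccc1)(c1ccccc1)C(C)(C)C | intermediate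
7 | triethyl orthoacetate | CCOC(C)(OCC)OCC | starting material
8 | 1-ethoxyvinyl ether of 6 (mixed ketene acetal) | CC#CCCC(OC(=C)OCC)C(=C)CO[Si](c1ccccc1)(c1ccccc1)C(C)(C)C | intermediate
9 | ethyl (4Z)-4-(TBDPSO-methyl)dec-4-en-8-ynoate | CC#CCC/C=C(\CO[Si](c1ccccc1)(c1ccccc1)C(C)(C)C)CCC(=O)OCC | intermediate
10 | (4Z)-4-(TBDPSO-methyl)dec-4-en-8-ynal | CC#CCC/C=C(\CO[Si](c1ccccc1)(c1ccccc1)C(C)(C)C)CCC=O | intermediate
11 | isopropenylmagnesium bromide | C=C(C)[Mg]Br | starting material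
12 | rac-(6Z)-2-methyl-6-(TBDPSO-methyl)dodeca-1,6-dien-10-yn-3-ol | CC#CCC/C=C(\CO[Si](c1ccccc1)(c1ccccc1)C(C)(C)C)CCC(O)C(C)=C | intermediate
13 | 1-ethoxyvinyl ether of 12 (mixed ketene acetal) | CC#CCC/C=C(\CO[Si](c1ccccc1)(c1ccccc1)C(C)(C)C)CCC(OC(=C)OCC)C(C)=C | intermediate
14 | ethyl (4E,8Z)-4-methyl-8-(TBDPSO-methyl)tetradeca-4,8-dien-12-ynoate | CC#CCC/C=C(\CO[Si](c1ccccc1)(c1ccccc1)C(C)(C)C)CC/C=C(\C)CCC(=O)OCC | intermediate
15 | (4E,8Z)-4-methyl-8-(TBDPSO-methyl)tetradeca-4,8-dien-12-ynal | CC#CCC/C=C(\CO[Si](c1ccccc1)(c1ccccc1)C(C)(C)C)CC/C=C(\C)CCC=O | intermediate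
16 | methyl acrylate | C=CC(=O)OC | starting material
17 | methyl rac-(6E,10Z)-3-hydroxy-6-methyl-2-methylidene-10-(TBDPSO-methyl)hexadeca-6,10-dien-14-ynoate | CC#CCC/C=C(\CO[Si](c1ccccc1)(c1ccccc1)C(C)(C)C)CC/C=C(\C)CCC(O)C(=C)C(=O)OC | intermediate
18 | methyl (2Z,6E,10Z)-2-(bromomethyl)-6-methyl-10-(TBDPSO-methyl)hexadeca-2,6,10-trien-14-ynoate | CC#CCC/C=C(\CO[Si](c1ccccc1)(c1ccccc1)C(C)(C)C)CC/C=C(\C)CC/C=C(\CBr)C(=O)OC | intermediate
19 | (2Z,6E,10Z)-2-(bromomethyl)-6-methyl-10-(TBDPSO-methyl)hexadeca-2,6,10-trien-14-yn-1-ol | CC#CCC/C=C(\CO[Si](c1ccccc1)(c1ccccc1)C(C)(C)C)CC/C=C(\C)CC/C=C(\CBr)CO | intermediate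
20 | (2Z,6E,10Z)-2-(bromomethyl)-1-(TBSO)-6-methyl-10-(TBDPSO-methyl)hexadeca-2,6,10-trien-14-yne | CC#CCC/C=C(\CO[Si](c1ccccc1)(c1ccccc1)C(C)(C)C)CC/C=C(\C)CC/C=C(\CBr)CO[Si](C)(C)C(C)(C)C | intermediate
21 | but-2-yn-1-ol | CC#CCO | starting material
22 | (2E,6E,10Z)-2-[(but-2-yn-1-yloxy)methyl]-1-(TBSO)-6-methyl-10-(TBDPSO-methyl)hexadeca-2,6,10-trien-14-yne | CC#CCC/C=C(\CO[Si](c1ccccc1)(c1ccccc1)C(C)(C)C)CC/C=C(\C)CC/C=C(\COCC#CC)CO[Si](C)(C)C(C)(C)C | intermediate
23 | (7Z,11E,15E)-12-methyl-8-(TBDPSO-methyl)-16-(TBSO-methyl)-1-oxacycloheptadeca-7,11,15-trien-3-yne | O1CC#CCC/C=C(\CO[Si](c2ccccc2)(c2ccccc2)C(C)(C)C)CC/C=C(\C)CC/C=C(/CO[Si](C)(C)C(C)(C)C)C1 | intermediate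
24 | 2-lithio derivative of 23 (α-alkoxy propargyllithium, configuration at C–Li not assigned) | [Li]C1C#CCC/C=C(\CO[Si](c2ccccc2)(c2ccccc2)C(C)(C)C)CC/C=C(\C)CC/C=C(/CO[Si](C)(C)C(C)(C)C)CO1 | intermediate
25 | (1R,6Z,10E,14S)-11-methyl-7-(TBDPSO-methyl)-14-[3-(TBSO)prop-1-en-2-yl]cyclotetradeca-6,10-dien-2-yn-1-ol | O[C@H]1C#CCC/C=C(\CO[Si](c2ccccc2)(c2ccccc2)C(C)(C)C)CC/C=C(\C)CC[C@H]1C(=C)CO[Si](C)(C)C(C)(C)C | intermediate
26 | cyclic sodium alkenyl(alkoxy)bis(2-methoxyethoxy)aluminate from 25 (Al on C4, O–Al chelate) | [Na+].COCCO[Al-]1(OCCOC)O[C@H]2/C=C1/CC/C=C(\CO[Si](c3ccccc3)(c3ccccc3)C(C)(C)C)CC/C=C(\C)CC[C@H]2C(=C)CO[Si](C)(C)C(C)(C)C | intermediate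
27 | (1R,2Z,6Z,10E,14S)-3-iodo-11-methyl-7-(TBDPSO-methyl)-14-[3-(TBSO)prop-1-en-2-yl]cyclotetradeca-2,6,10-trien-1-ol | O[C@H]1/C=C(\I)CC/C=C(\CO[Si](c2ccccc2)(c2ccccc2)C(C)(C)C)CC/C=C(\C)CC[C@H]1C(=C)CO[Si](C)(C)C(C)(C)C | intermediate
28 | (1S,2E,6Z,10E,14S)-3,11-dimethyl-7-(TBDPSO-methyl)-14-[3-(TBSO)prop-1-en-2-yl]cyclotetradeca-2,6,10-trien-1-ol | O[C@H]1/C=C(\C)CC/C=C(\CO[Si](c2ccccc2)(c2ccccc2)C(C)(C)C)CC/C=C(\C)CC[C@H]1C(=C)CO[Si](C)(C)C(C)(C)C | intermediate
29 | (1S,2E,6Z,10E,14S)-14-(3-hydroxyprop-1-en-2-yl)-3,11-dimethyl-7-(TBDPSO-methyl)cyclotetradeca-2,6,10-trien-1-ol | O[C@H]1/C=C(\C)CC/C=C(\CO[Si](c2ccccc2)(c2ccccc2)C(C)(C)C)CC/C=C(\C)CC[C@H]1C(=C)CO | intermediate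
30 | lactol of 31 (2-hydroxy in place of 2-oxo, anomer mixture) | C=C1C(O)O[C@H]2/C=C(\C)CC/C=C(\CO[Si](c3ccccc3)(c3ccccc3)C(C)(C)C)CC/C=C(\C)CC[C@@H]12 | intermediate
31 | (3aS,6E,10Z,14E,15aS)-6,14-dimethyl-3-methylidene-10-(TBDPSO-methyl)-3a,4,5,8,9,12,13,15a-octahydrocyclotetradeca[b]furan-2(3H)-one | C=C1C(=O)O[C@H]2/C=C(\C)CC/C=C(\CO[Si](c3ccccc3)(c3ccccc3)C(C)(C)C)CC/C=C(\C)CC[C@@H]12 | intermediate
32 | (3aS,6E,10Z,14E,15aS)-10-(hydroxymethyl)-6,14-dimethyl-3-methylidene-3a,4,5,8,9,12,13,15a-octahydrocyclotetradeca[b]furan-2(3H)-one | C=C1C(=O)O[C@H]2/C=C(\C)CC/C=C(\CO)CC/C=C(\C)CC[C@@H]12 | intermediate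
33 | [(3aS,6E,10Z,14E,15aS)-6,14-dimethyl-3-methylidene-2-oxo-2,3,3a,4,5,8,9,12,13,15a-decahydrocyclotetradeca[b]furan-10-yl]methyl acetate | C=C1C(=O)O[C@H]2/C=C(\C)CC/C=C(\COC(C)=O)CC/C=C(\C)CC[C@@H]12 | target

**Step count.** Total: 21 steps. Longest linear sequence: 20 steps (steps 1 and 3–21 from 1; equally steps 2–21 from 3).

**Steps most likely to fail**

Step 15. The chiral amide may discriminate the two enantiotopic C2 protons only partly in a flexible 17-membered ring, giving low enantiomeric purity, and a [1,2]-shift may compete. Fallback: from 23, ring contraction with achiral n-BuLi (THF, −78 → −20 °C) relies only on the substrate-controlled syn selectivity and should give 25 as a racemate, that is 25 together with its enantiomer (1S,6Z,10E,14R)-11-methyl-7-(TBDPSO-methyl)-14-[3-(TBSO)prop-1-en-2-yl]cyclotetradeca-6,10-dien-2-yn-1-ol F1. Lipase-catalysed kinetic resolution (Amano lipase PS, vinyl acetate, t-BuOMe, 30 °C) should acylate F1, the enantiomer favoured by the empirical rule for carbinols with a slim alkynyl and a bulky branched substituent, to the (1S,14R)-acetate F2. Unreacted 25 is separated by chromatography and the route is rejoined at 25 (step 16).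

Step 9. The amine-catalysed addition may be too slow for an α-unbranched aliphatic aldehyde, so that aldehyde self-condensation and acrylate oligomerisation overtake it. Fallback: from 15, aldol addition of the lithium enolate of methyl 2-(phenylselanyl)propanoate (LDA, THF, −78 °C) should give methyl (6E,10Z)-3-hydroxy-2,6-dimethyl-2-(phenylselanyl)-10-(TBDPSO-methyl)hexadeca-6,10-dien-14-ynoate F3 (diastereomer mixture). Oxidation (H2O2, pyridine, CH2Cl2, 0 °C → rt) and selenoxide syn-elimination toward the methyl group should give 17, where the route is rejoined.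

Step 14. Intermolecular metathesis (oligomers, cyclic dimer) may outrun ring closure. Fallback: the ring is closed at the O–C17 bond instead. From 20, alkyne cross-metathesis with an excess of 1,4-bis(4-methoxybenzyloxy)but-2-yne (same Mo alkylidyne, toluene, 5 Å MS) should give (2Z,6E,10Z)-2-(bromomethyl)-1-(TBSO)-16-(4-methoxybenzyloxy)-6-methyl-10-(TBDPSO-methyl)hexadeca-2,6,10-trien-14-yne F4; tolerance of the allylic bromide by the catalyst is assumed by analogy with alkyl halides. DDQ (CH2Cl2, pH 7 buffer) should release (6Z,10E,14Z)-15-(bromomethyl)-16-(TBSO)-11-methyl-7-(TBDPSO-methyl)hexadeca-6,10,14-trien-2-yn-1-ol F5. Slow addition of F5 to NaH in THF at high dilution (macro-Williamson etherification) should give 23, where the route is rejoined.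

**Further compounds**

F1 | step 15 | (1S,6Z,10E,14R)-11-methyl-7-(TBDPSO-methyl)-14-[3-(TBSO)prop-1-en-2-yl]cyclotetradeca-6,10-dien-2-yn-1-ol (enantiomer of 25) | O[C@@H]1C#CCC/C=C(\CO[Si](c2ccccc2)(c2ccccc2)C(C)(C)C)CC/C=C(\C)CC[C@@H]1C(=C)CO[Si](C)(C)C(C)(C)C
F2 | step 15 | (1S,6Z,10E,14R)-11-methyl-7-(TBDPSO-methyl)-14-[3-(TBSO)prop-1-en-2-yl]cyclotetradeca-6,10-dien-2-yn-1-yl acetate | CC(=O)O[C@@H]1C#CCC/C=C(\CO[Si](c2ccccc2)(c2ccccc2)C(C)(C)C)CC/C=C(\C)CC[C@@H]1C(=C)CO[Si](C)(C)C(C)(C)C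
F3 | step 9 | methyl (6E,10Z)-3-hydroxy-2,6-dimethyl-2-(phenylselanyl)-10-(TBDPSO-methyl)hexadeca-6,10-dien-14-ynoate | CC#CCC/C=C(\CO[Si](c1ccccc1)(c1ccccc1)C(C)(C)C)CC/C=C(\C)CCC(O)C(C)([Se]c1ccccc1)C(=O)OC
F4 | step 14 | (2Z,6E,10Z)-2-(bromomethyl)-1-(TBSO)-16-(4-methoxybenzyloxy)-6-methyl-10-(TBDPSO-methyl)hexadeca-2,6,10-trien-14-yne | COc1ccc(COCC#CCC/C=C(\CO[Si](c2ccccc2)(c2ccccc2)C(C)(C)C)CC/C=C(\C)CC/C=C(\CBr)CO[Si](C)(C)C(C)(C)C)cc1
F5 | step 14 | (6Z,10E,14Z)-15-(bromomethyl)-16-(TBSO)-11-methyl-7-(TBDPSO-methyl)hexadeca-6,10,14-trien-2-yn-1-ol | OCC#CCC/C=C(\CO[Si](c1ccccc1)(c1ccccc1)C(C)(C)C)CC/C=C(\C)CC/C=C(\CBr)CO[Si](C)(C)C(C)(C)C
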